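**Strategy.** Everything rests on cutting ring C at C2–C3 and O1–C8a. The 2,3-dihydro-4-pyranone made of O1, C2, C3, C4, C4a and C8a, with its C2 aryl group, C3 oxygen and C4 ketone, is what an aldehyde and a 1-alkoxy-3-silyloxy diene deliver. One catalytic asymmetric hetero-Diels–Alder (Mukaiyama aldol–cyclisation) step joins TIPS-protected vanillin to a 3-methoxy-5,6-bis(silyloxy)hexa-3,5-dienoate, closes ring C, sets C2 and C3, and leaves a C8–C7 acetate arm on C8a. The diene is made by deconjugative protonation, since direct enol silylation would take the more acidic methylene beside the ester. Ring A is then grown with a prenylmalonate and closed by Claisen condensation onto C4a.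

Key step: step 7

Assumption: the (S)-3,3'-diiodo-BINOL ligand is taken to steer the enol silane onto the Si face of the aldehyde, which gives 2R; if the facial sense proves to be the reverse, the (R)-ligand is used with nothing else changed.
Remark: the double-bond geometry drawn for the two silyl dienes and the configuration at the malonate-derived carbon of the β-keto ester are not carried into the target, so mixtures there are harmless.

Step 1
Reactants: 1 tert-butyl acetoacetate
Product: 2 tert-butyl (E)-3-methoxybut-2-enoate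
Conditions: HC(OMe)3, H2SO4 (cat.), MeOH, rt
Reagents that add atoms: trimethyl orthoformate, COC(OC)OC
Why: Acid-catalysed ketalisation of the ketone by the orthoformate and loss of methanol (enol ether formation from a β-keto ester) should give the conjugated, thermodynamically preferred E enol ether, the tert-butyl ester being inert to catalytic acid at room temperature.

Step 2
Reactants: 3 methyl glycolate
Product: 4 methyl 2-[(tert-butyldimethylsilyl)oxy]acetate
Conditions: TBSCl, imidazole, CH2Cl2, rt
Reagents that add atoms: tert-butyldimethylsilyl chloride, CC(C)(C)[Si](C)(C)Cl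
Why: Imidazole-promoted O-silylation of a primary alcohol is routine and installs the bulky, non-chelating silyl ether that stays on the future O3 until the last step.

Step 3
Reactants: 2 tert-butyl (E)-3-methoxybut-2-enoate; 4 methyl 2-[(tert-butyldimethylsilyl)oxy]acetate
Product: 5 tert-butyl (2E)-6-[(tert-butyldimethylsilyl)oxy]-3-methoxy-5-oxohex-2-enoate
Conditions: 2 (2.1 equiv), LiN(iPr)2 (2.1 equiv), THF, -78 °C; then 4 (1.0 equiv), -78 to -40 °C; AcOH, -78 °C
Reagents that add atoms: none
Why: Kinetic γ-deprotonation of the β-methoxy enoate gives a vinylogous ester enolate that undergoes crossed Claisen acylation at its γ-carbon, the second equivalent of enolate deprotonating the more acidic product so that no second addition occurs, while the tert-butyl ester blocks lactonisation to a 2-pyranone.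

Step 4
Reactants: 5 tert-butyl (2E)-6-[(tert-butyldimethylsilyl)oxy]-3-methoxy-5-oxohex-2-enoate
Product: 6 tert-butyl (2E,4Z)-6-[(tert-butyldimethylsilyl)oxy]-3-methoxy-5-[(trimethylsilyl)oxy]hexa-2,4-dienoate
Conditions: LiN(SiMe3)2 (1.05 equiv), THF, -78 °C; TMSCl, -78 to 0 °C; pentane, filtration under argon
Reagents that add atoms: chlorotrimethylsilane, C[Si](C)(C)Cl
Why: The base removes a proton from the doubly activated C4 methylene and O-silylation of that enolate on the ketone oxygen (silyl enol ether formation) should give the fully conjugated dienoate without regiochemical ambiguity.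

Step 5
Reactants: 6 tert-butyl (2E,4Z)-6-[(tert-butyldimethylsilyl)oxy]-3-methoxy-5-[(trimethylsilyl)oxy]hexa-2,4-dienoate
Product: 8 tert-butyl (3Z,5Z)-6-[(tert-butyldimethylsilyl)oxy]-3-methoxy-5-[(trimethylsilyl)oxy]hexa-3,5-dienoate, via lithium trienolate 7 (not isolated)
Conditions: LiN(iPr)2 (1.1 equiv), THF–DMPU, -78 °C; AcOH (1.1 equiv) in THF, -78 °C; pentane, filtration under argon
Reagents that add atoms: none
Why: The only acidic protons left in 6 are those at C6, so deprotonation gives the extended ester enolate, and its kinetic protonation at the α-carbon (deconjugative isomerisation of a 2,4-dienoate to a 3,5-dienoate, as known for sorbate esters) should place the silyloxy diene at C3–C6 beside an intact CH2CO2tBu group.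

Step 6
Reactants: 9 vanillin
Product: 10 3-methoxy-4-[(triisopropylsilyl)oxy]benzaldehyde
Conditions: TIPSCl, imidazole, DMF, rt
Reagents that add atoms: triisopropylsilyl chloride, CC(C)[Si](Cl)(C(C)C)C(C)C
Why: Standard phenol silylation gives an aryl TIPS ether that is sturdier than a TBS ether toward the amine base used later for ring A closure and still falls to fluoride at the end.

Step 7
Reactants: 8 tert-butyl (3Z,5Z)-6-[(tert-butyldimethylsilyl)oxy]-3-methoxy-5-[(trimethylsilyl)oxy]hexa-3,5-dienoate; 10 3-methoxy-4-[(triisopropylsilyl)oxy]benzaldehyde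
Product: 12 tert-butyl 2-[(2R,3R)-3-[(tert-butyldimethylsilyl)oxy]-2-{3-methoxy-4-[(triisopropylsilyl)oxy]phenyl}-4-oxo-3,4-dihydro-2H-pyran-6-yl]acetate, via aldol adduct 11 (not isolated)
Conditions: Zr(OtBu)4 (10 mol %), (S)-3,3'-I2-BINOL (12 mol %), n-PrOH (80 mol %), H2O (20 mol %), toluene, -20 °C; then TFA (cat.), CH2Cl2, 0 °C
Reagents that add atoms: none
Why: The chiral Lewis acid formed from Zr(OtBu)4 and the diiodo-BINOL binds the aldehyde, and the silyl enol ether terminus C6 of 8 (the future C3) adds to the carbonyl carbon through an open transition state, giving 11 after loss of the trimethylsilyl group; acid then drives 6-endo-trig addition of the new hydroxyl oxygen (future O1) to the methoxy-bearing carbon (future C8a) and loss of methanol, which closes ring C as the vinylogous ester. The closest known reaction type is the catalytic asymmetric hetero-Diels–Alder reaction, in its Mukaiyama aldol–cyclisation mode, of aromatic aldehydes with 4-substituted 1-alkoxy-3-silyloxy dienes under chiral BINOL-derived Lewis acids. C2 is set by catalyst control of the aldehyde face (Si-face attack gives 2R), and C3 by the anti preference of the open transition state, in which the bulky silyloxy group cannot chelate the metal. The step needs bond formation at C6 only and ring closure at the methoxy-bearing carbon only, which the diene secures because C6 is its sole enol silane terminus and the methoxy group its sole vinylogous leaving group. Should some 2,3-cis isomer form, enolisation at C3 beside the C4 ketone (under the acid used here, or with a trace of Et3N) should bring it to the diequatorial trans compound without touching C2. The tert-butyl ester and both silyl ethers should tolerate the brief, catalytic acid treatment.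

Step 8
Reactants: 13 diethyl malonate; 14 prenyl bromide
Product: 15 diethyl 2-(3-methylbut-2-en-1-yl)malonate
Conditions: 13 (1.5 equiv), NaOEt (1.0 equiv), EtOH, 0 °C to rt
Reagents that add atoms: none
Why: Malonic ester alkylation by SN2 attack at the primary allylic carbon is classical, and the excess of malonate limits dialkylation.

Step 9
Reactants: 15 diethyl 2-(3-methylbut-2-en-1-yl)malonate
Product: 16 potassium 2-(ethoxycarbonyl)-5-methylhex-4-enoate
Conditions: KOH (1.0 equiv), EtOH, rt
Reagents that add atoms: potassium hydroxide, [K+].[OH-]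
Why: Mono-saponification of a malonate stops after one ester because the carboxylate formed deactivates the second ester and the half-ester salt separates from ethanol.

Step 10
Reactants: 12 tert-butyl 2-[(2R,3R)-3-[(tert-butyldimethylsilyl)oxy]-2-{3-methoxy-4-[(triisopropylsilyl)oxy]phenyl}-4-oxo-3,4-dihydro-2H-pyran-6-yl]acetate
Product: 17 2-[(2R,3R)-3-[(tert-butyldimethylsilyl)oxy]-2-{3-methoxy-4-[(triisopropylsilyl)oxy]phenyl}-4-oxo-3,4-dihydro-2H-pyran-6-yl]acetic acid
Conditions: TFA/CH2Cl2 (1:4), 0 °C; toluene co-evaporation below 20 °C; used at once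
Reagents that add atoms: none
Why: Acidolysis of the tert-butyl ester with loss of isobutene frees the acid without base, so neither the vinylogous ester nor C3 meets hydroxide, and the aryl TIPS ether and the electron-poor α-keto TBS ether should survive cold trifluoroacetic acid.

Step 11
Reactants: 17 2-[(2R,3R)-3-[(tert-butyldimethylsilyl)oxy]-2-{3-methoxy-4-[(triisopropylsilyl)oxy]phenyl}-4-oxo-3,4-dihydro-2H-pyran-6-yl]acetic acid; 16 potassium 2-(ethoxycarbonyl)-5-methylhex-4-enoate
Product: 20 ethyl 2-{2-[(2R,3R)-3-[(tert-butyldimethylsilyl)oxy]-2-{3-methoxy-4-[(triisopropylsilyl)oxy]phenyl}-4-oxo-3,4-dihydro-2H-pyran-6-yl]acetyl}-5-methylhex-4-enoate (both epimers at the prenyl-bearing carbon), via acyl imidazolide 18 (not isolated), via acylmalonic acid 19 (not isolated)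
Conditions: CDI, THF, 0 °C; then added to 16 (2.5 equiv), MgCl2, Et3N, MeCN, 0 °C to rt; aq. KHSO4
Reagents that add atoms: none
Why: In this Masamune–Brooks chain extension the acyl imidazolide acylates at carbon the chelated enolate generated from the malonate half-ester with MgCl2 and Et3N, and decarboxylation on acidic work-up leaves the β-keto ester with the prenyl group already on the future C6, so no regioselective prenylation is needed later.

Step 12
Reactants: 20 ethyl 2-{2-[(2R,3R)-3-[(tert-butyldimethylsilyl)oxy]-2-{3-methoxy-4-[(triisopropylsilyl)oxy]phenyl}-4-oxo-3,4-dihydro-2H-pyran-6-yl]acetyl}-5-methylhex-4-enoate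
Product: 21 (2R,3R)-3-[(tert-butyldimethylsilyl)oxy]-5,7-dihydroxy-2-{3-methoxy-4-[(triisopropylsilyl)oxy]phenyl}-6-(3-methylbut-2-en-1-yl)-2,3-dihydro-4H-chromen-4-one
Conditions: DBU (3 equiv), MeCN, 0 °C to rt; AcOH
Reagents that add atoms: none
Why: Deprotonation at C8 gives a dienolate whose C4a terminus attacks the ethyl ester in a six-membered Claisen (Dieckmann-type) closure, and loss of ethanol with enolisation aromatises ring A to the phloroglucinol (polyketide-type cyclisation as used for chromones), the anionic state throughout keeping C3–H non-acidic so that C2 and C3 are not disturbed.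

Step 13
Reactants: 21 (2R,3R)-3-[(tert-butyldimethylsilyl)oxy]-5,7-dihydroxy-2-{3-methoxy-4-[(triisopropylsilyl)oxy]phenyl}-6-(3-methylbut-2-en-1-yl)-2,3-dihydro-4H-chromen-4-one
Product: 22 (2R,3R)-3-[(tert-butyldimethylsilyl)oxy]-5-hydroxy-7-methoxy-2-{3-methoxy-4-[(triisopropylsilyl)oxy]phenyl}-6-(3-methylbut-2-en-1-yl)-2,3-dihydro-4H-chromen-4-one
Conditions: MeOH, PPh3, DIAD, THF, 0 °C to rt
Reagents that add atoms: methanol, CO
Why: Mitsunobu etherification should alkylate only the acidic 7-OH because the 5-OH is locked in a hydrogen bond to the C4 carbonyl, and the neutral conditions spare the base-sensitive flavanonol.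

Step 14
Reactants: 22 (2R,3R)-3-[(tert-butyldimethylsilyl)oxy]-5-hydroxy-7-methoxy-2-{3-methoxy-4-[(triisopropylsilyl)oxy]phenyl}-6-(3-methylbut-2-en-1-yl)-2,3-dihydro-4H-chromen-4-one
Product: 23 (2R,3R)-3,5-dihydroxy-2-(4-hydroxy-3-methoxyphenyl)-7-methoxy-6-(3-methylbut-2-en-1-yl)-2,3-dihydro-4H-chromen-4-one
Conditions: Bu4NF, AcOH (1:1), THF, 0 °C to rt
Reagents that add atoms: none
Why: Fluoride buffered with acetic acid cleaves both the aryl TIPS and the alkyl TBS ether through Si–F bond formation without building up phenoxide or enolate, so the 2,3-trans stereocentres and the prenyl group should survive.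

**Compound list**

1 | tert-butyl acetoacetate | CC(=O)CC(=O)OC(C)(C)C | starting material
2 | tert-butyl (E)-3-methoxybut-2-enoate | CC(C)(C)OC(=O)/C=C(/OC)C | intermediate
3 | methyl glycolate | COC(=O)CO | starting material
4 | methyl 2-[(tert-butyldimethylsilyl)oxy]acetate | COC(=O)CO[Si](C)(C)C(C)(C)C | intermediate
5 | tert-butyl (2E)-6-[(tert-butyldimethylsilyl)oxy]-3-methoxy-5-oxohex-2-enoate | CC(C)(C)OC(=O)/C=C(/OC)CC(=O)CO[Si](C)(C)C(C)(C)C | intermediate
6 | tert-butyl (2E,4Z)-6-[(tert-butyldimethylsilyl)oxy]-3-methoxy-5-[(trimethylsilyl)oxy]hexa-2,4-dienoate | CC(C)(C)OC(=O)/C=C(/OC)\C=C(/O[Si](C)(C)C)CO[Si](C)(C)C(C)(C)C | intermediate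
7 | lithium trienolate of 6 (lithium 1-tert-butoxy-6-[(tert-butyldimethylsilyl)oxy]-3-methoxy-5-[(trimethylsilyl)oxy]hexa-1,3,5-trien-1-olate) | CC(C)(C)OC(O[Li])=C/C(OC)=C/C(O[Si](C)(C)C)=C/O[Si](C)(C)C(C)(C)C | intermediate
8 | tert-butyl (3Z,5Z)-6-[(tert-butyldimethylsilyl)oxy]-3-methoxy-5-[(trimethylsilyl)oxy]hexa-3,5-dienoate | CC(C)(C)OC(=O)C/C(OC)=C/C(O[Si](C)(C)C)=C/O[Si](C)(C)C(C)(C)C | intermediate
9 | vanillin | COc1cc(C=O)ccc1O | starting material
10 | 3-methoxy-4-[(triisopropylsilyl)oxy]benzaldehyde | COc1cc(C=O)ccc1O[Si](C(C)C)(C(C)C)C(C)C | intermediate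
11 | tert-butyl (3Z,6R,7R)-6-[(tert-butyldimethylsilyl)oxy]-7-hydroxy-3-methoxy-7-{3-methoxy-4-[(triisopropylsilyl)oxy]phenyl}-5-oxohept-3-enoate | COc1cc([C@@H](O)[C@@H](O[Si](C)(C)C(C)(C)C)C(=O)/C=C(\OC)CC(=O)OC(C)(C)C)ccc1O[Si](C(C)C)(C(C)C)C(C)C | intermediate
12 | tert-butyl 2-[(2R,3R)-3-[(tert-butyldimethylsilyl)oxy]-2-{3-methoxy-4-[(triisopropylsilyl)oxy]phenyl}-4-oxo-3,4-dihydro-2H-pyran-6-yl]acetate | COc1cc([C@H]2OC(CC(=O)OC(C)(C)C)=CC(=O)[C@@H]2O[Si](C)(C)C(C)(C)C)ccc1O[Si](C(C)C)(C(C)C)C(C)C | intermediate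
13 | diethyl malonate | CCOC(=O)CC(=O)OCC | starting material
14 | prenyl bromide | CC(C)=CCBr | starting material
15 | diethyl 2-(3-methylbut-2-en-1-yl)malonate | CCOC(=O)C(CC=C(C)C)C(=O)OCC | intermediate
16 | potassium 2-(ethoxycarbonyl)-5-methylhex-4-enoate | CCOC(=O)C(CC=C(C)C)C(=O)[O-].[K+] | intermediate
17 | 2-[(2R,3R)-3-[(tert-butyldimethylsilyl)oxy]-2-{3-methoxy-4-[(triisopropylsilyl)oxy]phenyl}-4-oxo-3,4-dihydro-2H-pyran-6-yl]acetic acid | COc1cc([C@H]2OC(CC(=O)O)=CC(=O)[C@@H]2O[Si](C)(C)C(C)(C)C)ccc1O[Si](C(C)C)(C(C)C)C(C)C | intermediate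
18 | 1-{2-[(2R,3R)-3-[(tert-butyldimethylsilyl)oxy]-2-{3-methoxy-4-[(triisopropylsilyl)oxy]phenyl}-4-oxo-3,4-dihydro-2H-pyran-6-yl]acetyl}-1H-imidazole | COc1cc([C@H]2OC(CC(=O)n3ccnc3)=CC(=O)[C@@H]2O[Si](C)(C)C(C)(C)C)ccc1O[Si](C(C)C)(C(C)C)C(C)C | intermediate
19 | 2-(ethoxycarbonyl)-2-{2-[(2R,3R)-3-[(tert-butyldimethylsilyl)oxy]-2-{3-methoxy-4-[(triisopropylsilyl)oxy]phenyl}-4-oxo-3,4-dihydro-2H-pyran-6-yl]acetyl}-5-methylhex-4-enoic acid | COc1cc([C@H]2OC(CC(=O)C(CC=C(C)C)(C(=O)O)C(=O)OCC)=CC(=O)[C@@H]2O[Si](C)(C)C(C)(C)C)ccc1O[Si](C(C)C)(C(C)C)C(C)C | intermediate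
20 | ethyl 2-{2-[(2R,3R)-3-[(tert-butyldimethylsilyl)oxy]-2-{3-methoxy-4-[(triisopropylsilyl)oxy]phenyl}-4-oxo-3,4-dihydro-2H-pyran-6-yl]acetyl}-5-methylhex-4-enoate (epimers at the prenyl-bearing carbon) | COc1cc([C@H]2OC(CC(=O)C(CC=C(C)C)C(=O)OCC)=CC(=O)[C@@H]2O[Si](C)(C)C(C)(C)C)ccc1O[Si](C(C)C)(C(C)C)C(C)C | intermediate
21 | (2R,3R)-3-[(tert-butyldimethylsilyl)oxy]-5,7-dihydroxy-2-{3-methoxy-4-[(triisopropylsilyl)oxy]phenyl}-6-(3-methylbut-2-en-1-yl)-2,3-dihydro-4H-chromen-4-one | COc1cc([C@H]2Oc3cc(O)c(CC=C(C)C)c(O)c3C(=O)[C@@H]2O[Si](C)(C)C(C)(C)C)ccc1O[Si](C(C)C)(C(C)C)C(C)C | intermediate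
22 | (2R,3R)-3-[(tert-butyldimethylsilyl)oxy]-5-hydroxy-7-methoxy-2-{3-methoxy-4-[(triisopropylsilyl)oxy]phenyl}-6-(3-methylbut-2-en-1-yl)-2,3-dihydro-4H-chromen-4-one | COc1cc([C@H]2Oc3cc(OC)c(CC=C(C)C)c(O)c3C(=O)[C@@H]2O[Si](C)(C)C(C)(C)C)ccc1O[Si](C(C)C)(C(C)C)C(C)C | intermediate
23 | (2R,3R)-3,5-dihydroxy-2-(4-hydroxy-3-methoxyphenyl)-7-methoxy-6-(3-methylbut-2-en-1-yl)-2,3-dihydro-4H-chromen-4-one | COc1cc([C@H]2Oc3cc(OC)c(CC=C(C)C)c(O)c3C(=O)[C@@H]2O)ccc1O | target

**Step count.** Total: 14 steps. Longest linear sequence: 10 steps (steps 1, 3, 4, 5, 7, 10, 11, 12, 13, 14).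

**Steps most likely to fail**

1. Step 7. Facial or anti selectivity in the aldol event may be poor, or the diene may lose its enol silyl group to the protic additive before the carbon–carbon bond forms. Fallback, setting out from 5 and 10 and returning at 12: the lithium dianion of 5 (LiN(iPr)2, 2.2 equiv, THF, -78 °C, deprotonation at C4 and then at C6) is added to 10 and reacts at its terminal carbon in the manner of a β-keto ester dianion. This should give the racemic aldol adduct tert-butyl (2E)-6-[(tert-butyldimethylsilyl)oxy]-7-hydroxy-3-methoxy-7-{3-methoxy-4-[(triisopropylsilyl)oxy]phenyl}-5-oxohept-2-enoate F1 as a mixture of diastereomers. Catalytic TFA in CH2Cl2 should cyclise F1 with loss of methanol and equilibrate C3, giving the racemic trans pyranone tert-butyl 2-[(2R*,3R*)-3-[(tert-butyldimethylsilyl)oxy]-2-{3-methoxy-4-[(triisopropylsilyl)oxy]phenyl}-4-oxo-3,4-dihydro-2H-pyran-6-yl]acetate F2 as the racemate. Preparative chromatography of F2 on a chiral stationary phase then returns 12.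

2. Step 5. The trienolate may be reprotonated at its terminal carbon, returning the conjugated dienoate, or the enol silyl group may be lost during the quench. Fallback, setting out from 6 and returning at 12: the trienolate 7 is silylated on oxygen with TMSCl instead of being protonated. This should give the silyl ketene acetal 1-tert-butoxy-6-[(tert-butyldimethylsilyl)oxy]-3-methoxy-1,5-bis[(trimethylsilyl)oxy]hexa-1,3,5-triene F3 as a triene with no carbon acid left to isomerise. Under zirconium catalysis as in step 7, with 3,3'-I2-BINOL of whichever handedness this triene requires for the 2R product, F3 should react with 10 at its terminal silyloxy-bearing carbon (bis-vinylogous Mukaiyama aldol), and the acid work-up restores the tert-butyl ester and closes the ring, giving 12.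

3. Step 11. The activated vinylogous β-keto acid may acylate itself or lose carbon dioxide before it meets the malonate. Fallback, setting out from 12 and 16 and returning at 20, with the polarity reversed so that no activated form of 17 is needed: 16 is converted with oxalyl chloride (DMF cat., CH2Cl2) into ethyl 2-(chlorocarbonyl)-5-methylhex-4-enoate F4 and used crude. Under soft enolisation (MgBr2·OEt2, iPr2NEt, CH2Cl2, 0 °C) F4 should C-acylate 12 at its acidic exocyclic methylene. This gives 1-tert-butyl 5-ethyl 2-[(2R,3R)-3-[(tert-butyldimethylsilyl)oxy]-2-{3-methoxy-4-[(triisopropylsilyl)oxy]phenyl}-4-oxo-3,4-dihydro-2H-pyran-6-yl]-4-(3-methylbut-2-en-1-yl)-3-oxopentanedioate F5 as a mixture of diastereomers. Cleavage of the tert-butyl ester of F5 (TMSOTf, 2,6-lutidine, CH2Cl2, then aqueous work-up) and decarboxylation of the resulting β-keto acid give 20.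

**Further compounds**

F1 | step 7 | tert-butyl (2E)-6-[(tert-butyldimethylsilyl)oxy]-7-hydroxy-3-methoxy-7-{3-methoxy-4-[(triisopropylsilyl)oxy]phenyl}-5-oxohept-2-enoate (racemic, both diastereomers) | COc1cc(C(O)C(O[Si](C)(C)C(C)(C)C)C(=O)C/C(OC)=C\C(=O)OC(C)(C)C)ccc1O[Si](C(C)C)(C(C)C)C(C)C
F2 | step 7 | tert-butyl 2-[(2R*,3R*)-3-[(tert-butyldimethylsilyl)oxy]-2-{3-methoxy-4-[(triisopropylsilyl)oxy]phenyl}-4-oxo-3,4-dihydro-2H-pyran-6-yl]acetate (racemate, 2,3-trans) | COc1cc(C2OC(CC(=O)OC(C)(C)C)=CC(=O)C2O[Si](C)(C)C(C)(C)C)ccc1O[Si](C(C)C)(C(C)C)C(C)C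
F3 | step 5 | 1-tert-butoxy-6-[(tert-butyldimethylsilyl)oxy]-3-methoxy-1,5-bis[(trimethylsilyl)oxy]hexa-1,3,5-triene | CC(C)(C)OC(O[Si](C)(C)C)=C/C(OC)=C/C(O[Si](C)(C)C)=C/O[Si](C)(C)C(C)(C)C
F4 | step 11 | ethyl 2-(chlorocarbonyl)-5-methylhex-4-enoate | CCOC(=O)C(CC=C(C)C)C(Cl)=O
F5 | step 11 | 1-tert-butyl 5-ethyl 2-[(2R,3R)-3-[(tert-butyldimethylsilyl)oxy]-2-{3-methoxy-4-[(triisopropylsilyl)oxy]phenyl}-4-oxo-3,4-dihydro-2H-pyran-6-yl]-4-(3-methylbut-2-en-1-yl)-3-oxopentanedioate | COc1cc([C@H]2OC(C(C(=O)OC(C)(C)C)C(=O)C(CC=C(C)C)C(=O)OCC)=CC(=O)[C@@H]2O[Si](C)(C)C(C)(C)C)ccc1O[Si](C(C)C)(C(C)C)C(C)C
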